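## Structural features

The target is a 9,9'-epoxylignan. It has one oxolane ring (O1, C2–C5) whose C2 and C5 are plain CH2 groups, a 4-hydroxy-3,5-dimethoxyphenyl (syringyl) carbinol on C3 and a syringylmethyl group on C4. Each aromatic ring is joined to the heterocycle through one carbon atom, and there is no other ring and no ring fusion. Three stereocentres stand in a row: the carbinol carbon (S), C3 (R) and C4 (R). The two ring substituents are trans, and in the zigzag C2–C3–carbinol carbon–aryl the hydroxyl group and C4 lie on the same side. The fragile parts are the two electron-rich 2,6-dimethoxyphenols, which oxidise easily, and above all the para-hydroxybenzylic alcohol, which can lose water to a quinone methide under acid or base and so lose its configuration. The finished ring has no functional handle, so the real difficulty is to fix the absolute configuration of the C3/C4 pair and then of the exocyclic carbinol, while two nearly identical aryl units enter at different oxidation levels. The key step exploits the fact that the carbinol carbon–C3 bond joins two carbons that are both acceptor sites in their obvious precursors, an aryl aldehyde carbon and the β-carbon of a butenolide. C4 is the α-carbon of that butenolide, and C5 and C2 map onto its carbonyl and acetal carbons.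

## Logic of the disconnections

**20 to 19.** The two phenolic O–H bonds are replaced by O–CH2Ph bonds. This cut comes last in the forward sense because the free phenols and the para-hydroxybenzylic alcohol of 20 tolerate neither strong base, alkylating agents nor acid. The gain is that every earlier compound is a robust aryl ether. The demand is a neutral cleavage that removes two aryl benzyl ethers faster than it touches the secondary benzylic C–OH bond, run on material free of sulfur.

**19 to 18.** The carbinol C–H bond is cut and the carbon is raised to the ketone level. This is the oxidation level at which an acyl anion equivalent delivers that carbon. The gain is that three stereocentres become two. The demand is delivery of hydride to one face of an aryl ketone whose other substituent is a branched ring carbon. C3 is now α to a carbonyl group, but its trans arrangement is the more stable one.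

**18 to 17.** The C=O bond is exchanged for the two C–S bonds of a six-membered dithioacetal. A free ketone would be reduced by hydride and would form a hemiketal with the γ-hydroxyl group of 15, which leads to the wrong ring. The mask is therefore kept until the oxolane exists. The gain is a carbon that is inert through two steps and that was a nucleophile earlier. The demand is an unmasking near neutrality that leaves C3 and the electron-rich arenes alone.

**17 to 15 (through 16).** The C5–O1 bond is cut. Both ends of the ether are primary carbons, so no stereocentre is involved and either hydroxyl group may be the one activated. The gain is an acyclic chain whose two hydroxymethyl groups are the reduced ends of a four-carbon dicarbonyl unit. The demand is activation of one hydroxyl group only, and capture by oxygen rather than by a dithiane sulfur.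

**15 to 14.** No skeletal bond is cut. C5 is raised to a lactone carbonyl and C2 to an acetal carbon bearing the alkoxy residue of 10, and the ring oxygen reconnects them. This uncovers an enolisable lactone with a controlling group next to C3. The gain is that the C3/C4 pair becomes the β/α pair of one small ring. The demand is that hydride takes both carbons fully to the CH2OH level and expels 10, without touching C–S or O–benzyl bonds or the two stereocentres.

**14 to 4, 11 and 6 (through 12 and 13).** The carbinol carbon–C3 bond and the C4–CH2Ar bond are cut. This is the most convergent cut available, since it splits the skeleton into its two aryl units and the four-carbon core. It removes two stereocentres, leaving only the acetal centre of 11. The demand is threefold. The aldehyde-derived carbon of 4 must act as a nucleophile (12) and add 1,4. It must add anti to the acetal substituent. The enolate 13 must then be alkylated by 6 anti to the group just introduced.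

**4 and 6 to 2, then to 1.** In 4 the two C–S bonds are cut to give 2 and 3. In 6 the C–Br bond is traced through the C–OH bond of 5 to the C=O bond of 2. In 2 the O–CH2Ph bond is cut to give 1. Both aryl building blocks thus come from one protected aldehyde, which halves the preparative effort. The only demand is that 6, an electron-rich benzylic halide, is used soon after it is made.

**11 to 9 and 10, and 9 to 7 (through 8).** The acetal C–O bond of 11 is cut to give 9 and 10. In 9 the two new C–O bonds and the lost formyl carbon are traced through 8 to 7. The gain is a chiral, enantiopure four-carbon acceptor from two bulk chemicals. The demand is that one acetal diastereomer can be obtained pure, for which crystallisation combined with epimerisation of the acetal carbon is relied upon.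

## Other disconnections considered

**Alternative 1:**
- **Cut.** The ring is opened at C5–O1, but the carbon electrophile is an oxetane CH2 group instead of a sulfonate. The oxolane alcohol A1 would come from the oxetanyl propanol A2. In A2 the oxetane C3 is the future C4, one oxetane CH2 is the future C5 and the other is the future exocyclic CH2.
- **Forward key step.** The catalyst is Co(salen)OTf (trivalent cobalt; salen = dianion of N,N'-bis(3,5-di-tert-butylsalicylidene)cyclohexane-1,2-diamine). It would bind the oxetane oxygen, and the primary hydroxyl group of A2 would open one of the two diastereotopic CH2–O bonds. This closes the five-membered ring, sets C4 and frees a CH2OH group.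
- **In its favour.** The step is catalytic and needs no separate activation of a hydroxyl group, because ring strain drives it. It uses no sulfur, and it leaves the configuration of C4 to a catalyst that exists in both mirror-image forms. The carbinol/C3 pair of A2 has a syn-aldol relationship and could be laid down early by an auxiliary-controlled syn aldol reaction with 2. As a way to the carbinol centre this is at least the equal of the late ketone reduction of the chosen plan, and it avoids any epimerisable ketone.
- **Against it here.** A1 carries CH2OH where the target has CH2Ar, so the second aryl ring is still missing. A β-branched primary alcohol would have to be activated and joined to an aryl-metal reagent in an sp3–sp2 coupling, followed by desilylation and debenzylation. The well-explored substrates of this ring opening are achiral oxetanes with unbranched tethers. A2 is chiral and branched next to the nucleophilic arm, so catalyst and substrate preferences may agree or clash. A cationic Lewis acid next to an electron-rich benzylic silyl ether also invites ionisation.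
- **Comparison.** In structure, the alternative uses the latent symmetry CH2–C4–CH2, whereas the chosen plan uses the 1,4-dioxygenated four-carbon backbone. In mechanism, both close the ring by SN2 attack of oxygen at a primary carbon and are equals there. In step economy, the alternative brings in the two aryl groups at two separate stages and would need roughly fourteen operations in a mostly linear order, against twelve in three converging branches.

**Alternative 2:**
- **Cut.** The first cut is the ring bond C2–C3; the second, later one is the carbinol carbon–aryl bond. The aldehyde A3 would come from the seven-membered vinyl acetal A4. In A4 the O–CH2–O carbon is the future C2, the two enol ether carbons are the future C3 and the formyl carbon, and the only stereocentre is the future C4.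
- **Forward key step.** BF3·OEt2 or Me3SiOTf would break the acetal C–O bond on the enol side. The enolate and the oxocarbenium ion remain linked through the O–CH2–CH chain and recombine at carbon. This contracts the ring to the oxolane and places the formyl group on C3. It should sit trans to the arylmethyl group for steric reasons and, because the aldehyde can epimerise, for thermodynamic ones as well.
- **In its favour.** The step is an isomerisation that loses no atom. The ring appears directly at the ether oxidation level, so steps 8 and 9 of the chosen plan have no counterpart. There is neither sulfur nor a stoichiometric auxiliary. On atom economy and on compatibility with the final hydrogenolysis this is the better plan.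
- **Against it here.** The absolute configuration hangs on the single stereocentre of A4. That centre would have to come from an enantioselective double-bond shift in the 4,7-dihydro isomer or from a resolved diol, a less secure source than a crystalline acetal. The oxocarbenium ion of a formaldehyde acetal is the least stabilised of its kind, so ionisation is harder, and acetal exchange between molecules or capture by the electron-rich arene can compete. The later aryl-metal addition to A3 is also ill-disposed. In the Felkin–Anh arrangement with C4 as the large group, the aryl nucleophile takes the place that hydride takes in step 11. This points to the opposite carbinol configuration, so oxidation to 18 and the reduction of step 11 would still be needed.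
- **Comparison.** In structure, both plans draw C3/C4 from one small heterocycle. In mechanism, a cationic rearrangement stands against an anionic three-component coupling. In step economy, the counts come out about equal (A4 in about five steps, then contraction, aryl addition, oxidation and steps 11 and 12). However, two of the alternative's steps rest on thinner analogy than any step of the chosen plan.

**Alternative 3:**
- **Cut.** The cuts are C4–C5 and C5–O1, and C5 is supplied by carbon monoxide. The lactol A5 would come from the homoallylic alcohol A6, an (E)-configured aryl-conjugated alkene that already holds both aryl rings, the silylated carbinol and C3.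
- **Forward key step.** Rh(acac)(CO)2 is used with a catalytic phosphorus ligand that exchanges reversibly with the primary hydroxyl group. This would deliver the rhodium hydride from within the tether, so that the formyl group ends on the alkene carbon nearer the hydroxyl group (future C4) and hydrogen on the benzylic carbon. The hydroxy aldehyde then closes to A5.
- **In its favour.** One catalytic step makes a C–C bond, a C–O bond, the ring and C4 from synthesis gas. A6 is short to make: syn aldol reaction of a 4-arylbut-3-enoyl imide with 2, silylation, then reductive removal of the auxiliary. The carbinol centre is again set early, and no sulfur is involved. At about ten operations in all, this alternative is better than the chosen plan in total count and about equal in longest linear sequence.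
- **Against it here.** Aryl-conjugated alkenes have an inherent preference for rhodium, and hence formyl, at the benzylic carbon. This is the reverse of what is needed, so the tether would have to override an electronic bias. 1,2-Disubstituted alkenes also react slowly. C4 is controlled only by the allylic centre C3, although equilibration through the open hydroxy aldehyde favours trans, so on this safety net the two plans are equal. Removal of the lactol hydroxyl group needs a silane with a Lewis acid, conditions under which the electron-rich benzylic silyl ether can ionise.
- **Comparison.** In structure, both plans introduce both aryl groups before the ring is finished. In mechanism, the alternative's regiochemistry opposes the substrate's bias, whereas in the chosen plan every selectivity runs with the substrate's bias. In step economy, the alternative wins on paper, but its key step and the step after it are the least predictable of all those considered.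

Key step: step 7

Remark on the chemistry: the oxolane is numbered O1, C2, C3 (carbinol-bearing), C4 (arylmethyl-bearing), C5. With this numbering 20 is S at the carbinol carbon and 3R,4R in the ring. Lactone carbons C4 and C3 of 14 (both R) become oxolane C3 and C4 of 20 without any bond to them being broken.

Step 1
Reactants: 1 syringaldehyde (4-hydroxy-3,5-dimethoxybenzaldehyde)
Product: 2 4-benzyloxy-3,5-dimethoxybenzaldehyde
Conditions: BnBr, K2CO3, DMF, 60 °C
Reagents that add atoms: benzyl bromide, BrCc1ccccc1
Why: Williamson ether synthesis; the phenoxide of 1, although flanked by two methoxy groups, is alkylated readily by the unhindered benzylic halide. The benzyl ether withstands n-BuLi at low temperature, LiAlH4, NaH, MeI and borane and leaves at the end under neutral hydrogenolysis.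

Step 2
Reactants: 2 4-benzyloxy-3,5-dimethoxybenzaldehyde; 3 propane-1,3-dithiol
Product: 4 2-(4-benzyloxy-3,5-dimethoxyphenyl)-1,3-dithiane
Conditions: BF3·OEt2 (cat.), CH2Cl2, 0 °C to rt
Reagents that add atoms: none
Why: Lewis-acid-catalysed dithioacetalisation of an aromatic aldehyde; the six-membered dithiane forms readily and the aryl benzyl ether is inert to catalytic BF3·OEt2 at this temperature.

Step 3
Reactants: 2 4-benzyloxy-3,5-dimethoxybenzaldehyde
Product: 5 (4-benzyloxy-3,5-dimethoxyphenyl)methanol
Conditions: NaBH4, MeOH–THF, 0 °C
Reagents that add atoms: none
Why: Borohydride reduction of an aldehyde; nothing else in 2 is reducible under these conditions.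

Step 4
Reactants: 5 (4-benzyloxy-3,5-dimethoxyphenyl)methanol
Product: 6 4-benzyloxy-3,5-dimethoxybenzyl bromide
Conditions: PBr3, Et2O, 0 °C; used without storage
Reagents that add atoms: phosphorus tribromide, BrP(Br)Br
Why: Conversion of a primary benzylic alcohol into the bromide through its phosphite ester and SN2 attack of bromide. The electron-rich bromide is labile, so it is made cold and taken on at once.

Step 5
Reactants: 7 furfural
Product: 9 5-hydroxyfuran-2(5H)-one (racemic), via furan endoperoxide 8 (not isolated)
Conditions: O2, visible light, rose bengal (disodium 4,5,6,7-tetrachloro-2',4',5',7'-tetraiodofluorescein, cat.), MeOH, 0 °C to rt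
Reagents that add atoms: dioxygen, O=O
Why: Dye-sensitised photo-oxygenation; singlet oxygen adds to the furan diene in a [4+2] cycloaddition to give 8. Methanol then attacks the formyl group, and the fragmentation that follows breaks the O–O bond and releases the formyl carbon as methyl formate, leaving the hydroxybutenolide with both oxygen atoms of O2.

Step 6
Reactants: 9 5-hydroxyfuran-2(5H)-one; 10 (1R,2S,5R)-menthol
Product: 11 (5R)-5-[(1R,2S,5R)-menthyloxy]furan-2(5H)-one
Conditions: p-toluenesulfonic acid (cat.), toluene, Dean–Stark reflux; crystallisation from petroleum ether, mother liquor re-equilibrated with the acid and crystallised again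
Reagents that add atoms: none
Why: Acid-catalysed acetalisation at the pseudo-acid carbon with removal of water. The acetal carbon epimerises under the same acid and the 5R diastereomer is the one expected to crystallise, so crystallisation coupled with re-equilibration should funnel the material into the single isomer 11; the three centres of 10 are untouched.

Step 7
Reactants: 4 2-(4-benzyloxy-3,5-dimethoxyphenyl)-1,3-dithiane; 11 (5R)-5-[(1R,2S,5R)-menthyloxy]furan-2(5H)-one; 6 4-benzyloxy-3,5-dimethoxybenzyl bromide
Product: 14 (3R,4R,5R)-3-(4-benzyloxy-3,5-dimethoxybenzyl)-4-[2-(4-benzyloxy-3,5-dimethoxyphenyl)-1,3-dithian-2-yl]-5-[(1R,2S,5R)-menthyloxy]oxolan-2-one, via 2-lithio-dithiane 12 (not isolated), via lithium lactone enolate 13 (not isolated)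
Conditions: 4, n-BuLi, THF, −78 to −30 °C; 11, −78 °C; then 6, DMPU, −78 to −20 °C; aq. NH4Cl
Reagents that add atoms: n-butyllithium, [Li]CCCC (its lithium stands in 12 and 13 only and is gone in 14)
Why: n-BuLi removes the C2 proton of 4, which two sulfur atoms and the aryl ring make acidic, so that the former aldehyde carbon becomes the nucleophile 12 (Corey–Seebach polarity reversal). This hindered, charge-delocalised carbanion attacks the β-carbon of 11 rather than its carbonyl group and forms the carbinol carbon–C3 bond; any 1,2-adduct can revert, whereas the 1,4-adduct 13 is a stabilised lactone enolate. The closest known reaction type is the tandem conjugate addition of lithiated aryl dithioacetals to butenolides and 5-alkoxyfuran-2(5H)-ones with alkylation of the enolate in the same flask. The β-carbon (future C3) is set by the menthyloxy group on the neighbouring acetal carbon, which blocks one face of the flat ring so that 12 enters anti to it. The α-carbon (future C4) is set in the SN2 alkylation of 13 by 6, which takes place on the face away from the very bulky dithianyl group, so that the three ring centres of 14 end all-trans (3R,4R,5R). No ring is closed in this step. The selectivities needed are 1,4 over 1,2 addition and over removal of the acetal proton (secured by the soft anion and −78 °C), anti/anti facial control (secured by the two groups just named) and single C-alkylation (secured by the reactive benzylic bromide, by DMPU, which loosens the lithium enolate aggregates, and by the crowding around the remaining α-hydrogen). The absolute sense rests on the use of 11 as one crystalline 5R diastereomer.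

Step 8
Reactants: 14 the all-trans lactone acetal of step 7
Product: 15 (2R,3R)-2-(4-benzyloxy-3,5-dimethoxybenzyl)-3-[2-(4-benzyloxy-3,5-dimethoxyphenyl)-1,3-dithian-2-yl]butane-1,4-diol
Conditions: LiAlH4, THF, 0 °C to reflux; H2O, aq. NaOH work-up
Reagents that add atoms: none
Why: Hydride reduction of a lactone; the carbonyl carbon goes to a primary alkoxide, the ring oxygen is freed as a hemiacetal alkoxide that expels the alkoxide of 10, and the aldehyde so unmasked is reduced faster than it can enolise. C–S and O–benzyl bonds and both stereocentres are untouched, and 10 can be recovered.

Step 9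
Reactants: 15 the (2R,3R)-1,4-diol
Product: 17 (3R,4R)-4-(4-benzyloxy-3,5-dimethoxybenzyl)-3-[2-(4-benzyloxy-3,5-dimethoxyphenyl)-1,3-dithian-2-yl]oxolane, via sodium alkoxide monotosylate 16 (not isolated)
Conditions: NaH (2.2 equiv), THF, 0 °C; TsCl (1.05 equiv), 0 °C to rt
Reagents that add atoms: p-toluenesulfonyl chloride, Cc1ccc(cc1)S(=O)(=O)Cl, and sodium hydride, [Na+].[H-] (their atoms stand in 16 only and are gone in 17)
Why: One-pot sulfonylation and intramolecular Williamson etherification (5-exo-tet); the less hindered hydroxymethyl group is sulfonylated and the neighbouring alkoxide displaces the sulfonate at once, which outruns a second sulfonylation and attack by sulfur. Both carbons are primary, so either monotosylate gives the same ring and no stereocentre is touched.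

Step 10
Reactants: 17 the (3R,4R)-dithianyl oxolane
Product: 18 (4-benzyloxy-3,5-dimethoxyphenyl)[(3R,4R)-4-(4-benzyloxy-3,5-dimethoxybenzyl)oxolan-3-yl]methanone
Conditions: MeI, CaCO3, MeCN–H2O, 45 °C
Reagents that add atoms: water, O
Why: Alkylative dithioacetal hydrolysis; S-methylation turns sulfur into a leaving group, the aryl-stabilised thionium ion takes up water, and a second round gives the ketone. CaCO3 keeps the medium near neutral, so C3, now α to the carbonyl group, should hold its configuration (trans is also the more stable arrangement), and no oxidant comes near the electron-rich rings.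

Step 11
Reactants: 18 the (3R,4R)-aryl oxolanyl ketone
Product: 19 (S)-(4-benzyloxy-3,5-dimethoxyphenyl)[(3R,4R)-4-(4-benzyloxy-3,5-dimethoxybenzyl)oxolan-3-yl]methanol
Conditions: Me-CBS [1-methyl-3,3-diphenyltetrahydro-1H,3H-pyrrolo[1,2-c][1,3,2]oxazaborole, the enantiomer that delivers the S carbinol], BH3·SMe2, THF, −20 °C; MeOH quench
Reagents that add atoms: none
Why: Corey–Bakshi–Shibata reduction; the ketone binds to the ring boron of the catalyst–borane complex with the aryl group in the large-group position and hydride passes to one face, chosen by the catalyst enantiomer, to give the S carbinol (priorities OH > aryl > C3). The Felkin–Anh model with C4 as the large group anti to the incoming hydride points to the same face, so reagent and substrate should reinforce each other.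

Step 12
Reactants: 19 the (S)-carbinol bis(benzyl ether)
Product: 20 (S)-(4-hydroxy-3,5-dimethoxyphenyl)[(3R,4R)-4-(4-hydroxy-3,5-dimethoxybenzyl)oxolan-3-yl]methanol (target)
Conditions: H2 (1 atm), 10% Pd/C, EtOAc–EtOH, rt, stopped after uptake of two equivalents
Reagents that add atoms: none
Why: Catalytic hydrogenolysis of two aryl benzyl ethers, which in the absence of acid are cleaved much faster than a secondary benzylic alcohol. The neutral medium avoids quinone methide formation, so none of the three stereocentres is affected.

## Compound list

1 | syringaldehyde (4-hydroxy-3,5-dimethoxybenzaldehyde) | COc1cc(C=O)cc(OC)c1O | starting material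
2 | 4-benzyloxy-3,5-dimethoxybenzaldehyde | COc1cc(C=O)cc(OC)c1OCc1ccccc1 | intermediate
3 | propane-1,3-dithiol | SCCCS | starting material
4 | 2-(4-benzyloxy-3,5-dimethoxyphenyl)-1,3-dithiane | COc1cc(C2SCCCS2)cc(OC)c1OCc1ccccc1 | intermediate
5 | (4-benzyloxy-3,5-dimethoxyphenyl)methanol | COc1cc(CO)cc(OC)c1OCc1ccccc1 | intermediate
6 | 4-benzyloxy-3,5-dimethoxybenzyl bromide | COc1cc(CBr)cc(OC)c1OCc1ccccc1 | intermediate
7 | furfural | O=Cc1ccco1 | starting material
8 | 2,3,7-trioxabicyclo[2.2.1]hept-5-ene-1-carbaldehyde (furan endoperoxide, racemic, not isolated) | O=CC12OOC(C=C1)O2 | intermediate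
9 | 5-hydroxyfuran-2(5H)-one (racemic) | O=C1C=CC(O)O1 | intermediate
10 | (1R,2S,5R)-menthol | C[C@@H]1CC[C@H]([C@@H](C1)O)C(C)C | starting material
11 | (5R)-5-[(1R,2S,5R)-menthyloxy]furan-2(5H)-one | O=C1C=C[C@H](O[C@@H]2C[C@H](C)CC[C@H]2C(C)C)O1 | intermediate
12 | 2-lithio-2-(4-benzyloxy-3,5-dimethoxyphenyl)-1,3-dithiane (not isolated) | [Li]C1(c2cc(OC)c(OCc3ccccc3)c(OC)c2)SCCCS1 | intermediate
13 | lithium enolate of the (4R,5R) conjugate adduct, dithianyl group trans to menthyloxy (not isolated) | [Li]OC1=C[C@@H](C2(c3cc(OC)c(OCc4ccccc4)c(OC)c3)SCCCS2)[C@H](O[C@@H]2C[C@H](C)CC[C@H]2C(C)C)O1 | intermediate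
14 | (3R,4R,5R)-3-(4-benzyloxy-3,5-dimethoxybenzyl)-4-[2-(4-benzyloxy-3,5-dimethoxyphenyl)-1,3-dithian-2-yl]-5-[(1R,2S,5R)-menthyloxy]oxolan-2-one | COc1cc(C[C@H]2C(=O)O[C@@H](O[C@@H]3C[C@H](C)CC[C@H]3C(C)C)[C@@H]2C2(c3cc(OC)c(OCc4ccccc4)c(OC)c3)SCCCS2)cc(OC)c1OCc1ccccc1 | intermediate
15 | (2R,3R)-2-(4-benzyloxy-3,5-dimethoxybenzyl)-3-[2-(4-benzyloxy-3,5-dimethoxyphenyl)-1,3-dithian-2-yl]butane-1,4-diol | COc1cc(C[C@@H](CO)[C@H](CO)C2(c3cc(OC)c(OCc4ccccc4)c(OC)c3)SCCCS2)cc(OC)c1OCc1ccccc1 | intermediate
16 | sodium alkoxide of the monotosylate of 15, sulfonate on the hydroxymethyl group of the benzyl-bearing carbon (not isolated) | COc1cc(C[C@@H](COS(=O)(=O)c2ccc(C)cc2)[C@H](C[O-])C2(c3cc(OC)c(OCc4ccccc4)c(OC)c3)SCCCS2)cc(OC)c1OCc1ccccc1.[Na+] | intermediate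
17 | (3R,4R)-4-(4-benzyloxy-3,5-dimethoxybenzyl)-3-[2-(4-benzyloxy-3,5-dimethoxyphenyl)-1,3-dithian-2-yl]oxolane | COc1cc(C[C@H]2COC[C@@H]2C2(c3cc(OC)c(OCc4ccccc4)c(OC)c3)SCCCS2)cc(OC)c1OCc1ccccc1 | intermediate
18 | (4-benzyloxy-3,5-dimethoxyphenyl)[(3R,4R)-4-(4-benzyloxy-3,5-dimethoxybenzyl)oxolan-3-yl]methanone | COc1cc(C[C@H]2COC[C@@H]2C(=O)c2cc(OC)c(OCc3ccccc3)c(OC)c2)cc(OC)c1OCc1ccccc1 | intermediate
19 | (S)-(4-benzyloxy-3,5-dimethoxyphenyl)[(3R,4R)-4-(4-benzyloxy-3,5-dimethoxybenzyl)oxolan-3-yl]methanol | COc1cc(C[C@H]2COC[C@@H]2[C@H](O)c2cc(OC)c(OCc3ccccc3)c(OC)c2)cc(OC)c1OCc1ccccc1 | intermediate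
20 | (S)-(4-hydroxy-3,5-dimethoxyphenyl)[(3R,4R)-4-(4-hydroxy-3,5-dimethoxybenzyl)oxolan-3-yl]methanol | COc1cc(C[C@H]2COC[C@@H]2[C@H](O)c2cc(OC)c(O)c(OC)c2)cc(OC)c1O | target

## Step count and least certain steps

Total step count: 12. Longest linear sequence: 9 steps (1, 3, 4, 7, 8, 9, 10, 11, 12).

**Step 7 (key step).** The most likely failure is slow capture of the crowded enolate 13. While it waits for 6, three things can take over: proton exchange with product already formed, reversal of the conjugate addition on warming, or decay of the labile bromide. At the first stage, attack at the carbonyl group or removal of the acetal proton of 11 can compete, and the latter would also erode the 5R centre. The fallback separates the two bond formations. Setting out from 4 and 11, the enolate 13 is quenched cold with aq. NH4Cl. This gives the conjugate adduct (4R,5R)-4-[2-(4-benzyloxy-3,5-dimethoxyphenyl)-1,3-dithian-2-yl]-5-[(1R,2S,5R)-menthyloxy]oxolan-2-one F1, which can be purified. F1 is then enolised on its own with LiN(SiMe3)2 in THF–DMPU at −78 °C and alkylated with 6, again anti to the dithianyl group. This comes back to the route at 14.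

**Step 9.** The likely failures are sulfonylation of both hydroxyl groups, or attack of a dithiane sulfur on the activated CH2 group. The sulfur attack closes a five-membered sulfonium ring, and it competes because that sulfur sits at the same distance from the activated carbon as the alkoxide oxygen does. The fallback avoids any leaving group on carbon.
- Setting out from 14, KOH and NaBH4 in aqueous EtOH followed by acidification open the acetal ester, reduce the freed aldehyde and relactonise. The product is (3R,4R)-3-(4-benzyloxy-3,5-dimethoxybenzyl)-4-[2-(4-benzyloxy-3,5-dimethoxyphenyl)-1,3-dithian-2-yl]oxolan-2-one F2.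
- i-Bu2AlH in toluene at −78 °C gives the lactol (3R,4R)-3-(4-benzyloxy-3,5-dimethoxybenzyl)-4-[2-(4-benzyloxy-3,5-dimethoxyphenyl)-1,3-dithian-2-yl]oxolan-2-ol F3.
- Ionic reduction with Et3SiH and BF3·OEt2 in CH2Cl2 at −78 °C removes the lactol hydroxyl group and comes back to the route at 17.

**Step 10.** The likely failure is slow or incomplete unmasking, because the dithioacetal carbon is flanked by an aryl ring and a branched ring carbon. Forcing the reaction risks epimerisation at C3. The fallback changes from alkylative to oxidative activation with an isolated intermediate. Setting out from 17, one equivalent of mCPBA in CH2Cl2 at −78 °C oxidises one sulfur far faster than the arenes. This gives the monosulfoxide 2-(4-benzyloxy-3,5-dimethoxyphenyl)-2-[(3R,4R)-4-(4-benzyloxy-3,5-dimethoxybenzyl)oxolan-3-yl]-1,3-dithiane 1-oxide F4, as a mixture of sulfoxide isomers. Dilute aqueous HCl in THF then hydrolyses this much more labile dithioacetal S-oxide and comes back to the route at 18.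

**Step 11.** The likely failure is poor facial selectivity. The catalyst has to tell a flat aryl group from a branched oxolanyl group, a smaller difference than in aryl methyl ketones, and uncatalysed borane reduction can add a background. The fallback gives up catalyst control in favour of separation and recycling. Setting out from 18, reduction with NaBH4 in MeOH gives 19 together with its carbinol epimer (R)-(4-benzyloxy-3,5-dimethoxyphenyl)[(3R,4R)-4-(4-benzyloxy-3,5-dimethoxybenzyl)oxolan-3-yl]methanol F5. The two are separated by chromatography. F5 is oxidised back to 18 with MnO2 in CH2Cl2 and reduced again. The route is rejoined at 19.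

**Step 12.** The likely failures are poisoning of the catalyst by traces of sulfur carried over from step 10, and loss of the benzylic hydroxyl group by over-reduction. Over-reduction is a risk because the electron-rich ring weakens that C–O bond. The fallback exchanges the order of the last two operations. Setting out from 18, hydrogenolysis (H2, 10% Pd/C, EtOAc) is run at the ketone stage, where there is no benzylic C–O single bond to lose. It gives (4-hydroxy-3,5-dimethoxyphenyl)[(3R,4R)-4-(4-hydroxy-3,5-dimethoxybenzyl)oxolan-3-yl]methanone F6. Reduction of F6 with Me-CBS (enantiomer giving the S carbinol) and excess BH3·SMe2 then comes back to the route directly at 20; the phenols are held for the time being as aryloxyboranes and freed by the methanol quench.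

## Further compounds

F1 | step 7 | (4R,5R)-4-[2-(4-benzyloxy-3,5-dimethoxyphenyl)-1,3-dithian-2-yl]-5-[(1R,2S,5R)-menthyloxy]oxolan-2-one | O=C1C[C@@H](C2(c3cc(OC)c(OCc4ccccc4)c(OC)c3)SCCCS2)[C@H](O[C@@H]2C[C@H](C)CC[C@H]2C(C)C)O1
F2 | step 9 | (3R,4R)-3-(4-benzyloxy-3,5-dimethoxybenzyl)-4-[2-(4-benzyloxy-3,5-dimethoxyphenyl)-1,3-dithian-2-yl]oxolan-2-one | COc1cc(C[C@H]2C(=O)OC[C@@H]2C2(c3cc(OC)c(OCc4ccccc4)c(OC)c3)SCCCS2)cc(OC)c1OCc1ccccc1
F3 | step 9 | (3R,4R)-3-(4-benzyloxy-3,5-dimethoxybenzyl)-4-[2-(4-benzyloxy-3,5-dimethoxyphenyl)-1,3-dithian-2-yl]oxolan-2-ol (both anomers) | COc1cc(C[C@H]2C(O)OC[C@@H]2C2(c3cc(OC)c(OCc4ccccc4)c(OC)c3)SCCCS2)cc(OC)c1OCc1ccccc1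
F4 | step 10 | 2-(4-benzyloxy-3,5-dimethoxyphenyl)-2-[(3R,4R)-4-(4-benzyloxy-3,5-dimethoxybenzyl)oxolan-3-yl]-1,3-dithiane 1-oxide (sulfoxide isomers) | COc1cc(C[C@H]2COC[C@@H]2C2(c3cc(OC)c(OCc4ccccc4)c(OC)c3)S(=O)CCCS2)cc(OC)c1OCc1ccccc1
F5 | step 11 | (R)-(4-benzyloxy-3,5-dimethoxyphenyl)[(3R,4R)-4-(4-benzyloxy-3,5-dimethoxybenzyl)oxolan-3-yl]methanol | COc1cc(C[C@H]2COC[C@@H]2[C@@H](O)c2cc(OC)c(OCc3ccccc3)c(OC)c2)cc(OC)c1OCc1ccccc1
F6 | step 12 | (4-hydroxy-3,5-dimethoxyphenyl)[(3R,4R)-4-(4-hydroxy-3,5-dimethoxybenzyl)oxolan-3-yl]methanone | COc1cc(C[C@H]2COC[C@@H]2C(=O)c2cc(OC)c(O)c(OC)c2)cc(OC)c1O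
A1 | alternative 1 | {(3S,4R)-4-[(S)-(4-benzyloxy-3,5-dimethoxyphenyl)(tert-butyldimethylsilyloxy)methyl]oxolan-3-yl}methanol | OC[C@H]1COC[C@@H]1[C@H](O[Si](C)(C)C(C)(C)C)c1cc(OC)c(OCc2ccccc2)c(OC)c1
A2 | alternative 1 | (2R,3S)-3-(4-benzyloxy-3,5-dimethoxyphenyl)-3-(tert-butyldimethylsilyloxy)-2-(oxetan-3-yl)propan-1-ol | OC[C@@H](C1COC1)[C@H](O[Si](C)(C)C(C)(C)C)c1cc(OC)c(OCc2ccccc2)c(OC)c1
A3 | alternative 2 | (3R,4R)-4-(4-benzyloxy-3,5-dimethoxybenzyl)oxolane-3-carbaldehyde | COc1cc(C[C@H]2COC[C@@H]2C=O)cc(OC)c1OCc1ccccc1
A4 | alternative 2 | (5R)-5-(4-benzyloxy-3,5-dimethoxybenzyl)-4,5-dihydro-1,3-dioxepine | COc1cc(C[C@H]2COCOC=C2)cc(OC)c1OCc1ccccc1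
A5 | alternative 3 | (3R,4R)-3-(4-benzyloxy-3,5-dimethoxybenzyl)-4-[(S)-(4-benzyloxy-3,5-dimethoxyphenyl)(tert-butyldimethylsilyloxy)methyl]oxolan-2-ol (2R anomer drawn, anomers interconvert) | COc1cc(C[C@H]2[C@H](O)OC[C@@H]2[C@H](O[Si](C)(C)C(C)(C)C)c2cc(OC)c(OCc3ccccc3)c(OC)c2)cc(OC)c1OCc1ccccc1
A6 | alternative 3 | (2R,3E)-4-(4-benzyloxy-3,5-dimethoxyphenyl)-2-[(S)-(4-benzyloxy-3,5-dimethoxyphenyl)(tert-butyldimethylsilyloxy)methyl]but-3-en-1-ol | OC[C@@H](/C=C/c1cc(OC)c(OCc2ccccc2)c(OC)c1)[C@H](O[Si](C)(C)C(C)(C)C)c1cc(OC)c(OCc2ccccc2)c(OC)c1
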